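# Lancerodiol p-hydroxybenzoate: synthesis design by intramolecular de Mayo ring expansion

## The problem

Lancerodiol p-hydroxybenzoate (20) is a daucane, a cyclopentane trans-fused to a cycloheptenone. The locants used throughout are C1 (methyl-bearing fusion carbon), C2 and C3 (ring CH2), C4 (tertiary carbinol carrying the isopropyl group), C5 (fusion CH), C6 (CH–O ester), C7=C8(CH3), C9 (ketone) and C10 (CH2 back to C1). Four stereocentres must be delivered: quaternary C1, fully substituted C4, and the contiguous C5 and C6. Only C6 can be bought cheaply, so it has to dictate C1; the angular methyl on C1 can then direct attack at C4, and C5 can settle next to a C4 carbonyl while that carbonyl still exists. The seven-membered ring with its quaternary neighbour is poorly suited to direct cyclisation. The molecule and its precursors are also fragile: the C6 oxygen is β to any C4 carbonyl (E1cB loss), the γ-acyloxy enone isomerises with base, the tertiary alcohol dehydrates with acid, and the ester carries a free phenol. Any intermediate with carbonyls at both C4 and C9 poses a differentiation problem. The enabling feature is that C4 and C9 are 1,5-related through C5–C1–C10, which is what retro-aldol opening of a cyclobutanol leaves behind. In addition, the C9–C5–C6 array with the C8 methyl maps onto a 2-acyl-3-oxy-5-methylcyclopentanone, so a C5–C9 bond can be made early and broken again.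

## Retrosynthesis

**Ester (C6–O acyl bond).** Target 20 is traced through its phenol-silylated form 19 to lancerodiol 15 and 4-(tert-butyldimethylsilyloxy)benzoic acid 18 (from 4-hydroxybenzoic acid 16). The ester is cut last because an acyloxy group at C6 would not survive enolate or organometallic steps, whereas a silyl ether does. The forward reaction must acylate the secondary C6 hydroxyl in the presence of the tertiary C4 hydroxyl and finish with a non-basic phenol release.

**Enone (C7=C8).** Diol 15 comes from the silylated enone 14, which comes from enol silane 13 of the saturated C9 ketone 12. Carrying the enone through the photochemical step was rejected because a cycloheptenone is itself photoreactive. Because C1 bears no hydrogen, a C9 ketone can only be desaturated toward C8, so only the enol silane regiochemistry has to be right.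

**Isopropyl group (C4–C bond).** Alcohol 12 is cut to diketone 11. No step before ring formation can carry this group, because C4 must remain a carbonyl for the fragmentation. The forward addition must choose the cyclopentanone C4 over the cycloheptanone C9, must approach from the face opposite the C1 methyl, and must not enolise toward C5.

**Ring system (C1–C5 and C9–C10 formed, C5–C9 broken).** Diketone 11 is the retro-aldol product of cyclobutanol 10, the intramolecular [2+2] adduct of the enol of β-diketone 9. This removes both rings and two stereocentres at once and leaves a monocyclic cyclopentanone whose only permanent stereocentre is C6. Competing cuts either lose the C6 oxygen or build the quaternary centre intermolecularly (see below). The forward step needs straight regiochemistry, attack anti to the C6 silyloxy group, and neutral conditions so that no enolate β to the silyloxy group is formed.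

**Acyl side chain (C4–C5).** β-Diketone 9 is cut to ketone 5 and acyl donor 7, made from 4-methylpent-4-enoic acid 6. Amine/Lewis-acid enolisation at room temperature was set aside in favour of a kinetic lithium enolate at −78 °C. The enolate required sits β to the silyloxy group and should only be tolerated cold and briefly.

**Cyclopentanone.** Ketone 5 is traced through enone 4 and iodoenone 3 to silyl ether 2 and (R)-4-hydroxycyclopent-2-en-1-one 1. One-pot conjugate reduction–methylation of 2 would be shorter, but hydride reagents tend to attack unsubstituted cyclopentenones at the carbonyl, and slow enolate methylation invites proton transfer and silyloxy loss. Iodination, cross-coupling and hydrogenation cost one more step and involve no enolate.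

## Roads not taken

**Alternative 1:** The cut is at C1–CH3 and C5–C6, with the seven-membered ring closed later at C8–C9. In the forward step a chiral copper catalyst transfers methyl from an organoaluminium donor to enone A1, and the resulting enolate adds to iodo-enal A2 to give aldol A3.
- Merits: it is convergent and catalytic in chirality. The vinyl iodide and masked aldehyde of A3 set up a ring closure that puts the C9 oxygen and the C7=C8 bond in their final positions. C4 is then the only ketone when the isopropyl group is added. On these two counts it is better than the chosen plan, which needs a late desaturation (steps 9 and 10) and a ketone differentiation (step 8).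
- Weak points: conjugate methylation that creates a quaternary centre is less selective on cyclopentenones than on cyclohexenones. The enolate face at C5 must distinguish a methyl from a CH2R group on C1. The C6 configuration depends on an aldol with a labile (Z)-β-iodo enal. A3 is a β-hydroxy ketone prone to retro-aldol and dehydration.
- Against it the chosen plan sets a purchased C6 centre, a C1 centre fixed by the geometry of a cis-fused cyclobutane, and a C5 centre under thermodynamic control.

**Alternative 2:** The cut is at C1–C5 and C6–C7. In the forward step a Rh(I) catalyst joins the 1-siloxycyclopropyl alkene and the terminal alkyne of A4 in a (5+2) cycloaddition to give diene A5.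
- Merits: both rings form in one atom-economical step, and the C4 carbinol with its isopropyl group is already in place. No organometallic addition on the bicycle and no ketone differentiation are needed, which is better than the chosen plan.
- Weak points: an enantioenriched tertiary propargylic carbinol is required. A trisubstituted alkene must react to form the quaternary centre. C1 is controlled only by C4 through a flexible tether. A5 lacks the C6 oxygen and the C8 methyl, and its enol silane points toward C10, where no desaturation is possible. The endgame therefore needs hydroboration of C5=C6, methylation at C8 and desaturation.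
- The route to the bicycle is shorter but the route after it is longer. In the chosen plan diketone 11 already has all three oxygens and the C8 methyl on the right carbons.

**Alternative 3:** The cut is at C1–C10. In the forward step enol ether A6 undergoes a thermal Claisen ring expansion to cycloheptenone A7 while the C6–O bond breaks.
- Merits: no reagent is needed. The suprafacial shift transfers chirality from C6 to C1. The C8 methyl is in place. C4 (ketal) and C9 (ketone) emerge differentiated, which is better than in 11.
- Weak points: the C6 oxygen is consumed, since it becomes the C9 carbonyl oxygen. C6–O and C5–H must be rebuilt by hydroboration of the C5=C6 alkene next to the angular methyl. A6 needs a stereodefined tetrahydrofuran with an acid-labile exocyclic enol ether, which lengthens the front of the route.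
- The chosen plan keeps the C6 oxygen throughout and pays for it with the C4/C9 selectivity problem of step 8.

Key step: step 7

## Route

Remark: bicyclic compounds are named with the locants C1–C10 defined in "The problem" (not von Baeyer locants); the SMILES strings define the structures.

Assumption: β-diketone 9 is written as its ring enol; the two chelated enol tautomers interconvert rapidly and are treated as one compound.

Assumption: 5 is carried on as the cis isomer; any C8 epimer converges in step 10, where C8 becomes sp2.

Step 1
Reactants: 1 (R)-4-hydroxycyclopent-2-en-1-one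
Product: 2 (R)-4-(tert-butyldimethylsilyloxy)cyclopent-2-en-1-one
Conditions: TBSCl, Et3N, DMAP (cat.), CH2Cl2, 0 °C
Reagents that add atoms: tert-butyldimethylsilyl chloride, CC(C)(C)[Si](C)(C)Cl
Why: Standard O-silylation; the mild amine base at 0 °C should not eliminate or racemise the γ-oxygenated enone, and the C6 stereocentre is untouched.

Step 2
Reactants: 2 (R)-4-(tert-butyldimethylsilyloxy)cyclopent-2-en-1-one
Product: 3 (R)-4-(tert-butyldimethylsilyloxy)-2-iodocyclopent-2-en-1-one
Conditions: I2, pyridine, CH2Cl2, 0 °C to rt
Reagents that add atoms: iodine, II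
Why: α-Iodination of an enone by pyridine conjugate addition, iodination of the enolate and elimination; this reaction type is well established on 4-silyloxycyclopentenones and places the halogen on the future C8.

Step 3
Reactants: 3 (R)-4-(tert-butyldimethylsilyloxy)-2-iodocyclopent-2-en-1-one
Product: 4 (R)-4-(tert-butyldimethylsilyloxy)-2-methylcyclopent-2-en-1-one
Conditions: MeZnCl, Pd(dba)2/P(2-furyl)3 (cat.), THF–DMF, rt
Reagents that add atoms: methylzinc chloride, C[Zn]Cl
Why: Negishi cross-coupling of an α-iodoenone; the organozinc is neutral and does not add to the enone, so the base-sensitive γ-silyloxy enone should survive.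

Step 4
Reactants: 4 (R)-4-(tert-butyldimethylsilyloxy)-2-methylcyclopent-2-en-1-one
Product: 5 (2R,4S)-4-(tert-butyldimethylsilyloxy)-2-methylcyclopentan-1-one (methyl and silyloxy cis)
Conditions: H2 (1 atm), 10% Pd/C, EtOAc, rt
Reagents that add atoms: none
Why: Heterogeneous hydrogenation of the enone C=C; hydrogen should be delivered to the face opposite the silyloxy group, leaving the C8 methyl cis to it, and this temporary centre is removed again in step 10.

Step 5
Reactants: 6 4-methylpent-4-enoic acid
Product: 7 1-(4-methylpent-4-enoyl)-1H-benzotriazole
Conditions: 1H-benzotriazole, DCC, CH2Cl2, 0 °C to rt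
Reagents that add atoms: 1H-benzotriazole, c1ccc2[nH]nnc2c1
Why: Carbodiimide coupling to an N-acylbenzotriazole, a storable acyl donor that C-acylates ketone enolates.

Step 6
Reactants: 5 (2R,4S)-4-(tert-butyldimethylsilyloxy)-2-methylcyclopentan-1-one; 7 1-(4-methylpent-4-enoyl)-1H-benzotriazole
Product: 9 (3S,5R)-3-(tert-butyldimethylsilyloxy)-5-methyl-2-(4-methylpent-4-enoyl)cyclopentan-1-one as its chelated enol, via kinetic lithium enolate 8 (not isolated)
Conditions: LDA (2.1 equiv), THF, −78 °C; then 7, −78 °C; AcOH quench at −78 °C
Reagents that add atoms: none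
Why: Kinetic deprotonation takes the methylene (C5) rather than the methine (C8), and crossed Claisen-type C-acylation by the acylbenzotriazole follows; the second equivalent of base takes up the more acidic product. At −78 °C loss of silanolate from enolate 8 should be slow, and the diketonate formed is too stabilised to eliminate before the cold acidic quench.

Step 7
Reactants: 9 (3S,5R)-3-(tert-butyldimethylsilyloxy)-5-methyl-2-(4-methylpent-4-enoyl)cyclopentan-1-one as its chelated enol
Product: 11 (1R,5S,6S,8R)-6-(tert-butyldimethylsilyloxy)-1,8-dimethylbicyclo[5.3.0]decane-4,9-dione (trans-fused), via cyclobutanol photoadduct 10 (not isolated)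
Conditions: hν (medium-pressure Hg lamp, Pyrex, λ > 290 nm), degassed cyclohexane, 0.01 M, rt
Reagents that add atoms: none
Why: The chelated enol of 9 absorbs near 290 nm; its excited state bonds C5 to C1 (1,5-closure across the C4–C3–C2 tether), the 1,4-diradical collapses at C9–C10 to cyclobutanol 10, and this strained β-hydroxy ketone opens by retro-aldol cleavage of C5–C9 to the C9 ketone and the C4 enol, which ketonises to 11. The closest known reaction type is the intramolecular de Mayo reaction of 2-(alk-4-enoyl)cycloalkanone enols, which gives hydroazulenediones in this way. The cyclopentane closes by direct C5–C1 bond formation (five-membered 1,5-closure, necessarily cis-fused to the cyclobutane); the cycloheptanone is not closed by a new bond but results when C10–C1 is left inserted between C9 and C5 as the old ring bond breaks. C1 is controlled by C6: the alkene should add to the enol face opposite the C6 silyloxy group and the C8 methyl (both α), and because the bicyclo[3.2.0] junction must be cis the C1 methyl ends on the side of C5 that carries C6, which is the 1R configuration. C5 is flattened in the fragmentation and reset on ketonisation next to the C4 carbonyl, where it should settle thermodynamically in the trans-fused form with C4 anti to the C6 silyloxy group (5S). The step needs straight regiochemistry (reaction through the ring enol with 1,6-diene spacing), facial selectivity (the two α substituents) and survival of the β-silyloxy group (neutral aprotic medium, in which the fragmentation gives an enol and never an enolate). The Pyrex filter and the far stronger absorption of the enol than of the product ketones should limit secondary photolysis.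

Step 8
Reactants: 11 (1R,5S,6S,8R)-6-(tert-butyldimethylsilyloxy)-1,8-dimethylbicyclo[5.3.0]decane-4,9-dione
Product: 12 (1R,4R,5S,6S,8R)-6-(tert-butyldimethylsilyloxy)-4-hydroxy-1,8-dimethyl-4-(propan-2-yl)bicyclo[5.3.0]decan-9-one
Conditions: CeCl3 (anhydrous), i-PrMgCl (1.1 equiv), THF, −78 °C
Reagents that add atoms: isopropylmagnesium chloride, CC(C)[Mg]Cl
Why: Organocerium 1,2-addition; the weakly basic reagent should add without enolising C5, which would expel the silyloxy group. The cyclopentanone carbonyl is intrinsically more reactive than a cycloheptanone, and C9 is further shielded by its α-methyl and the neopentyl C10, so C4 should react first. Attack anti to the angular C1 methyl (α face) gives the 4R carbinol with the hydroxyl cis to that methyl.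

Step 9
Reactants: 12 (1R,4R,5S,6S,8R)-6-(tert-butyldimethylsilyloxy)-4-hydroxy-1,8-dimethyl-4-(propan-2-yl)bicyclo[5.3.0]decan-9-one
Product: 13 (1R,4R,5S,6S)-6-(tert-butyldimethylsilyloxy)-1,8-dimethyl-4-(propan-2-yl)-4,9-bis(trimethylsilyloxy)bicyclo[5.3.0]dec-8-ene
Conditions: TMSOTf (3 equiv), Et3N, CH2Cl2, 0 °C to rt
Reagents that add atoms: trimethylsilyl trifluoromethanesulfonate, C[Si](C)(C)OS(=O)(=O)C(F)(F)F
Why: Soft enolisation–silylation under equilibrating conditions should favour the tetrasubstituted C8=C9 enol silane over the strained C9=C10 isomer next to quaternary C1; the tertiary alcohol is capped as its TMS ether at the same time. Any C10 isomer cannot be desaturated (C1 has no hydrogen) and returns 12 on work-up.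

Step 10
Reactants: 13 (1R,4R,5S,6S)-6-(tert-butyldimethylsilyloxy)-1,8-dimethyl-4-(propan-2-yl)-4,9-bis(trimethylsilyloxy)bicyclo[5.3.0]dec-8-ene
Product: 14 (1R,4R,5S,6S)-6-(tert-butyldimethylsilyloxy)-1,8-dimethyl-4-(propan-2-yl)-4-(trimethylsilyloxy)bicyclo[5.3.0]dec-7-en-9-one
Conditions: Pd(OAc)2 (1.1 equiv), MeCN, rt
Reagents that add atoms: none
Why: Saegusa–Ito oxidation; the palladium enolate at C8 should lose a ring hydrogen from C7 to give the endocyclic 2-methylcycloheptenone, which removes the temporary C8 stereocentre.

Step 11
Reactants: 14 (1R,4R,5S,6S)-6-(tert-butyldimethylsilyloxy)-1,8-dimethyl-4-(propan-2-yl)-4-(trimethylsilyloxy)bicyclo[5.3.0]dec-7-en-9-one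
Product: 15 lancerodiol, (1R,4R,5S,6S)-4,6-dihydroxy-1,8-dimethyl-4-(propan-2-yl)bicyclo[5.3.0]dec-7-en-9-one
Conditions: HF·pyridine, pyridine, THF, 0 °C to rt
Reagents that add atoms: none
Why: Buffered fluoride desilylation removes both silyl ethers; the conditions are too mild to ionise the tertiary alcohol and not basic enough to isomerise the γ-hydroxy enone.

Step 12
Reactants: 16 4-hydroxybenzoic acid
Product: 18 4-(tert-butyldimethylsilyloxy)benzoic acid, via bis-silyl intermediate 17 (not isolated)
Conditions: TBSCl (2.2 equiv), imidazole, DMF, rt; then AcOH–THF–H2O, rt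
Reagents that add atoms: tert-butyldimethylsilyl chloride, CC(C)(C)[Si](C)(C)Cl
Why: Exhaustive silylation followed by selective hydrolysis; a silyl ester is far more labile than an aryl silyl ether, so only the acid is released.

Step 13
Reactants: 15 lancerodiol; 18 4-(tert-butyldimethylsilyloxy)benzoic acid
Product: 19 lancerodiol 6-[4-(tert-butyldimethylsilyloxy)benzoate]
Conditions: DCC, DMAP, CH2Cl2, 0 °C to rt
Reagents that add atoms: none
Why: Steglich esterification; the secondary allylic C6 hydroxyl should be acylated while the tertiary C4 hydroxyl is inert under these conditions, and the mild base should leave the γ-oxygenated enone intact.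

Step 14
Reactants: 19 lancerodiol 6-[4-(tert-butyldimethylsilyloxy)benzoate]
Product: 20 lancerodiol p-hydroxybenzoate, (1R,4R,5S,6S)-4-hydroxy-1,8-dimethyl-9-oxo-4-(propan-2-yl)bicyclo[5.3.0]dec-7-en-6-yl 4-hydroxybenzoate
Conditions: TBAF, AcOH (1:1), THF, 0 °C
Reagents that add atoms: none
Why: Aryl silyl ethers are cleaved rapidly by fluoride; buffering with acetic acid should prevent acyl migration to the C4 hydroxyl and base-induced isomerisation of the γ-acyloxy enone.

## Compound list

1 | (R)-4-hydroxycyclopent-2-en-1-one | O=C1C=C[C@H](O)C1 | starting material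
2 | (R)-4-(tert-butyldimethylsilyloxy)cyclopent-2-en-1-one | O=C1C=C[C@H](O[Si](C)(C)C(C)(C)C)C1 | intermediate
3 | (R)-4-(tert-butyldimethylsilyloxy)-2-iodocyclopent-2-en-1-one | O=C1C(I)=C[C@H](O[Si](C)(C)C(C)(C)C)C1 | intermediate
4 | (R)-4-(tert-butyldimethylsilyloxy)-2-methylcyclopent-2-en-1-one | CC1=C[C@H](O[Si](C)(C)C(C)(C)C)CC1=O | intermediate
5 | (2R,4S)-4-(tert-butyldimethylsilyloxy)-2-methylcyclopentan-1-one (cis) | C[C@@H]1C[C@H](O[Si](C)(C)C(C)(C)C)CC1=O | intermediate
6 | 4-methylpent-4-enoic acid | CC(=C)CCC(=O)O | starting material
7 | 1-(4-methylpent-4-enoyl)-1H-benzotriazole | CC(=C)CCC(=O)n1nnc2ccccc12 | intermediate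
8 | lithium (3S,5R)-3-(tert-butyldimethylsilyloxy)-5-methylcyclopent-1-en-1-olate (kinetic enolate of 5, not isolated) | C[C@@H]1C[C@H](O[Si](C)(C)C(C)(C)C)C=C1O[Li] | intermediate
9 | (3S,5R)-3-(tert-butyldimethylsilyloxy)-5-methyl-2-(4-methylpent-4-enoyl)cyclopentan-1-one, drawn as its chelated ring enol | C[C@@H]1C[C@H](O[Si](C)(C)C(C)(C)C)C(C(=O)CCC(C)=C)=C1O | intermediate
10 | cyclobutanol photoadduct: tricyclic 9-hydroxy-4-ketone with new bonds C1–C5 and C9–C10 on the face opposite the C6 silyloxy group (not isolated) | C[C@@H]1C[C@H](O[Si](C)(C)C(C)(C)C)[C@@]23C(=O)CC[C@]2(C)C[C@@]13O | intermediate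
11 | (1R,5S,6S,8R)-6-(tert-butyldimethylsilyloxy)-1,8-dimethylbicyclo[5.3.0]decane-4,9-dione (trans-fused) | C[C@@H]1C[C@H](O[Si](C)(C)C(C)(C)C)[C@H]2C(=O)CC[C@]2(C)CC1=O | intermediate
12 | (1R,4R,5S,6S,8R)-6-(tert-butyldimethylsilyloxy)-4-hydroxy-1,8-dimethyl-4-(propan-2-yl)bicyclo[5.3.0]decan-9-one | C[C@@H]1C[C@H](O[Si](C)(C)C(C)(C)C)[C@H]2[C@](O)(C(C)C)CC[C@]2(C)CC1=O | intermediate
13 | (1R,4R,5S,6S)-6-(tert-butyldimethylsilyloxy)-1,8-dimethyl-4-(propan-2-yl)-4,9-bis(trimethylsilyloxy)bicyclo[5.3.0]dec-8-ene | CC1=C(O[Si](C)(C)C)C[C@@]2(C)CC[C@@](O[Si](C)(C)C)(C(C)C)[C@@H]2[C@@H](O[Si](C)(C)C(C)(C)C)C1 | intermediate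
14 | (1R,4R,5S,6S)-6-(tert-butyldimethylsilyloxy)-1,8-dimethyl-4-(propan-2-yl)-4-(trimethylsilyloxy)bicyclo[5.3.0]dec-7-en-9-one | CC1=C[C@H](O[Si](C)(C)C(C)(C)C)[C@@H]2[C@](C)(CC[C@@]2(O[Si](C)(C)C)C(C)C)CC1=O | intermediate
15 | lancerodiol, (1R,4R,5S,6S)-4,6-dihydroxy-1,8-dimethyl-4-(propan-2-yl)bicyclo[5.3.0]dec-7-en-9-one | CC1=C[C@H](O)[C@@H]2[C@](C)(CC[C@@]2(O)C(C)C)CC1=O | intermediate
16 | 4-hydroxybenzoic acid | O=C(O)c1ccc(O)cc1 | starting material
17 | tert-butyldimethylsilyl 4-(tert-butyldimethylsilyloxy)benzoate (not isolated) | CC(C)(C)[Si](C)(C)OC(=O)c1ccc(O[Si](C)(C)C(C)(C)C)cc1 | intermediate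
18 | 4-(tert-butyldimethylsilyloxy)benzoic acid | CC(C)(C)[Si](C)(C)Oc1ccc(cc1)C(=O)O | intermediate
19 | lancerodiol 6-[4-(tert-butyldimethylsilyloxy)benzoate] | CC1=C[C@H](OC(=O)c2ccc(O[Si](C)(C)C(C)(C)C)cc2)[C@@H]2[C@](C)(CC[C@@]2(O)C(C)C)CC1=O | intermediate
20 | lancerodiol p-hydroxybenzoate | CC1=C[C@H](OC(=O)c2ccc(O)cc2)[C@@H]2[C@](C)(CC[C@@]2(O)C(C)C)CC1=O | target

## Step count and risk

Total step count: 14. Longest linear sequence: 12 steps (steps 1–4, 6–11, 13 and 14, from 1).

**Step 7 (key step).**
- What may go wrong: cycloaddition through the side-chain enol tautomer, or initial bonding of C5 to the alkene terminus C10 (1,6-closure, favoured by the methyl on C1). Either gives crossed adducts whose fragmentation does not lead to the hydroazulene. Lesser risks are alkene approach syn to the silyloxy group, ketonisation to the cis-fused C5 epimer, and slow photodegradation of 11.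
- Fallback: from 9, O-acylation with benzyl chloroformate and pyridine gives benzyl (3S,5R)-3-(tert-butyldimethylsilyloxy)-5-methyl-2-(4-methylpent-4-enoyl)cyclopent-1-en-1-yl carbonate F1, which fixes the ring enol double bond (an isomeric side-chain carbonate would be separated). Irradiation of F1 through Pyrex should give the benzyl carbonate of cyclobutanol 10 F2. Hydrogenolysis (H2, Pd/C, EtOAc) frees 10 under neutral conditions, and 10 fragments to rejoin the route at 11.

**Step 6.**
- What may go wrong: E1cB expulsion of silanolate from enolate 8 if it warms or lives too long, together with O-acylation and proton transfer between enolate and product.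
- Fallback: 6 is reduced (LiAlH4) to 4-methylpent-4-en-1-ol F3 and oxidised (Swern) to 4-methylpent-4-enal F4. Ketone 5 is converted with Bu2BOTf and i-Pr2NEt at −78 °C into its covalent boron enolate, which has little tendency to eliminate, and is added to F4 to give (2R,3S,5R)-3-(tert-butyldimethylsilyloxy)-2-(1-hydroxy-4-methylpent-4-en-1-yl)-5-methylcyclopentan-1-one F5 (carbinol epimers). Dess–Martin oxidation of F5 returns to the route at 9.

**Step 8.**
- What may go wrong: insufficient discrimination between the two ketones (addition at C9 or at both), hydride transfer from the isopropyl reagent instead of addition, or attack from the β face.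
- Fallback: if C9 competes it is evidently accessible, and that accessibility can be used to mask it. From 11, kinetic dioxolane formation (1,2-bis(trimethylsilyloxy)ethane, cat. TMSOTf, CH2Cl2, −78 °C) should give (1R,5S,6S,8R)-6-(tert-butyldimethylsilyloxy)-1,8-dimethylbicyclo[5.3.0]decane-4,9-dione 9-(ethylene ketal) F6. Isopropylcerium addition to its only ketone gives the 9-(ethylene ketal) of 12 F7. Mild hydrolysis (PPTS, aqueous acetone) rejoins the route at 12.

**Step 10 (with step 9).**
- What may go wrong: enolisation toward C10 in step 9, which is a dead end for desaturation; β-hydride loss from the methyl group to give an exocyclic methylene ketone; incomplete oxidation as palladium precipitates.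
- Fallback: from 12, direct dehydrogenation of the ketone with IBX in DMSO at 70 °C needs no enol silane and can only occur toward C8–C7. It should give (1R,4R,5S,6S)-6-(tert-butyldimethylsilyloxy)-4-hydroxy-1,8-dimethyl-4-(propan-2-yl)bicyclo[5.3.0]dec-7-en-9-one F8. Desilylation of F8 with HF·pyridine rejoins the route at 15.

## Further compounds

F1 | step 7 | benzyl (3S,5R)-3-(tert-butyldimethylsilyloxy)-5-methyl-2-(4-methylpent-4-enoyl)cyclopent-1-en-1-yl carbonate | C[C@@H]1C[C@H](O[Si](C)(C)C(C)(C)C)C(C(=O)CCC(C)=C)=C1OC(=O)OCc1ccccc1
F2 | step 7 | benzyl carbonate of cyclobutanol 10 (C9–OCO2Bn) | C[C@@H]1C[C@H](O[Si](C)(C)C(C)(C)C)[C@@]23C(=O)CC[C@]2(C)C[C@@]13OC(=O)OCc1ccccc1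
F3 | step 6 | 4-methylpent-4-en-1-ol | CC(=C)CCCO
F4 | step 6 | 4-methylpent-4-enal | CC(=C)CCC=O
F5 | step 6 | (2R,3S,5R)-3-(tert-butyldimethylsilyloxy)-2-(1-hydroxy-4-methylpent-4-en-1-yl)-5-methylcyclopentan-1-one (carbinol epimers) | C[C@@H]1C[C@H](O[Si](C)(C)C(C)(C)C)[C@@H](C(O)CCC(C)=C)C1=O
F6 | step 8 | (1R,5S,6S,8R)-6-(tert-butyldimethylsilyloxy)-1,8-dimethylbicyclo[5.3.0]decane-4,9-dione 9-(ethylene ketal) | C[C@@H]1C[C@H](O[Si](C)(C)C(C)(C)C)[C@H]2C(=O)CC[C@]2(C)CC13OCCO3
F7 | step 8 | 9-(ethylene ketal) of 12 | C[C@@H]1C[C@H](O[Si](C)(C)C(C)(C)C)[C@H]2[C@](O)(C(C)C)CC[C@]2(C)CC13OCCO3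
F8 | step 10 | (1R,4R,5S,6S)-6-(tert-butyldimethylsilyloxy)-4-hydroxy-1,8-dimethyl-4-(propan-2-yl)bicyclo[5.3.0]dec-7-en-9-one | CC1=C[C@H](O[Si](C)(C)C(C)(C)C)[C@@H]2[C@](C)(CC[C@@]2(O)C(C)C)CC1=O
A1 | alternative 1 | 3-(1,3-dioxolan-2-ylmethyl)cyclopent-2-en-1-one | O=C1CCC(CC2OCCO2)=C1
A2 | alternative 1 | (Z)-3-iodobut-2-enal | O=C/C=C(/C)I
A3 | alternative 1 | (2S,3R)-3-(1,3-dioxolan-2-ylmethyl)-2-[(1R,2Z)-1-hydroxy-3-iodobut-2-en-1-yl]-3-methylcyclopentan-1-one | C(C1OCCO1)[C@@]2(C)CCC(=O)[C@@H]2[C@@H](O)/C=C(/C)I
A4 | alternative 2 | tert-butyl({1-[(1E,5R)-2-methyl-5-(propan-2-yl)-5-(triethylsilyloxy)hept-1-en-6-yn-1-yl]cyclopropyl}oxy)dimethylsilane | C#C[C@](O[Si](CC)(CC)CC)(C(C)C)CC/C(C)=C/C1(O[Si](C)(C)C(C)(C)C)CC1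
A5 | alternative 2 | (1R,4R)-9-(tert-butyldimethylsilyloxy)-1-methyl-4-(propan-2-yl)-4-(triethylsilyloxy)bicyclo[5.3.0]deca-5,9-diene | C1CC(O[Si](C)(C)C(C)(C)C)=C[C@@]2(C)CC[C@@](O[Si](CC)(CC)CC)(C(C)C)C2=C1
A6 | alternative 3 | 7-methyl-6-[(2S,4S)-4-methyl-5-methylideneoxolan-2-yl]-1,4-dioxaspiro[4.4]non-6-ene | C=C1O[C@@H](C[C@@H]1C)C1=C(C)CCC12OCCO2
A7 | alternative 3 | (1R,8S)-1,8-dimethylbicyclo[5.3.0]dec-5-ene-4,9-dione 4-(ethylene ketal) | C[C@H]1CC=C2C3(OCCO3)CC[C@]2(C)CC1=O
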